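## Analysis of the target

Guidongnin C (35) is a 6,7-seco-ent-kauranoid. With ent-kaurane numbering it has ring A (C1–C5, C10) cis-fused to a γ-lactone (C6(=O)–O–C19 across C4–C5), a δ-lactone (C7(=O)–O–C20) fused to ring C across C8–C9, and a bicyclo[3.2.1]octane made of ring C (C8, C9, C11, C12, C13, C14) and ring D (C8, C14, C13, C16, C15). There are eight stereocentres (C4, C5, C10, C9, C8, C11, C13, C16), three of them quaternary (C4, C8, C10), and the C9–C10 bond joins a quaternary carbon to a tertiary one flanked by quaternary C8. On ring C the C15–C16 bridge lies on one face, while C10 (axial on C9), the equatorial C11 hydroxyl and the C7 carbonyl lie on the other. The C16 methyl points to the endo side (towards C11/C12), the arrangement that arises when hydrogen is delivered to the exo face; C16–H is α to the C15 ketone and can epimerise. Other sensitive sites are the C15 ketone (next to C8 bearing C7, so open to retro-Claisen attack by alkoxides), C5–H α to the C6 lactone, both lactones and the secondary alcohol. The difficulty is a bicyclo[3.2.1]octane whose quaternary bridgehead carries two carbonyl groups, next to the crowded C9–C10 bond, with C11 and C13 substituents on opposite faces of ring C. The strategy rests on C8: it bears two carbonyl carbons, C7 and C15, so it can be carried as an achiral C(CO2Me)2 group, and ring D can be closed by acylating a C16 carbanion with the one ester that is cis to the C13 arm.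

## Retrosynthetic reasoning

**35 ⇒ 34 (C16–H).** The last bond made is C16–H, from the C16 phenyl sulfone. The sulfone is the group that made C16 nucleophilic, and removing it last means the epimerisable C16 centre is formed by kinetic protonation and sees no later acid or base.

**34 ⇒ 30 (oxidation level and protecting groups).** The C6 lactone goes back to a methyl acetal, so that C5–H is not acidic when a strong base is used. The δ-lactone goes back to a C7 methyl ester plus a benzyl-protected O20, and O11 to a silyl ether. The forward steps are acetal hydrolysis, lactol oxidation, debenzylation and lactonisation.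

**30 ⇒ 29 (C15–C16, the key cut).** C15 is a carbonyl carbon and C16 is α to it, so the bond has natural acylation polarity once C16 carries a sulfone. Cutting here, and not at C8–C15 or C8–C14, leaves C8 with two identical ester groups, so the quaternary stereocentre C8 disappears from the problem. The forward reaction must form a carbanion only at C16 and must use only the ester cis to the C13 arm; the ring guarantees the latter.

**29 ⇒ 27 (O11 and C7).** The C11 oxygen is traced back to a bridged lactone in which it is acylated by the C7 carbonyl. This lactone is what the ring C closure delivers and it protects O11 without an extra group. Forward, it must be opened to the gem-dimethyl diester and O11 capped at once.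

**27 ⇒ 26 (C8–C14).** Ring C is opened at C8–C14, an alkylation of a 1,3-dicarbonyl carbon by a primary halide, which is reliable even when it creates a quaternary centre. The tether fixes which face of C8 is alkylated.

**26 ⇒ 12 + 25 (C9–C10).** This is the most crowded bond and is best made by adding a tertiary C10 radical to C9 of a doubly activated alkene, because radical additions have early transition states. A butenolide is used in place of an open alkylidene malonate: the C11 substituent on the ring directs the radical anti, which becomes the required cis relation of C10 and O11 on ring C. The C10 configuration follows from the shape of the cis-fused ring A acetal. The cut is convergent.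

**25 ⇒ 19 ⇒ 17 (C8=C9 and C9/C14).** The butenolide alkene comes from an intramolecular Knoevenagel condensation of an O11-bound malonate with a C9 aldehyde. C9 and C14 are the two alkene carbons of a cyclopentene, whose ring holds C11 and C13 in a defined 1,3-relation. The malonate 18 is attached to O11 with inversion, which gives the trans relation.

**17 ⇒ 16 ⇒ 14 + 15 (C13–C16).** The C13–C16 bond is made by allylic alkylation of the enantiopure monoacetate 15 with the stabilised carbanion of 14, which comes from 13. Net retention puts C16 where the acetate was; the ester that made the carbanion soft is then removed.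

**12 ⇒ 10 ⇒ 9 (C10–O and C10–C20).** The radical precursor is the half-oxalate of a tertiary alcohol, which comes from adding a benzyloxymethyl group to the C10 ketone. The carbinol configuration is irrelevant.

**9 ⇒ 6 ⇒ 5 ⇒ 1 + 2 (C5–C6 and C4–C19).** C6 is attached to C5 through the regiodefined enolate produced by conjugate addition. The conjugate addition of an alkenyl group from 2 to 1 sets the quaternary C4, and the alkenyl group is later cut down to C19.

## Alternatives that were turned down

**Alternative 1:** The disconnection is C12–C13. In the forward step a base would enolise the methyl group (C12) of an acetyl substituent on C9, and the enolate would add to C13, the β-carbon of a 2-methylcyclopentenone spiro-fused at C8. This closes ring C and gives A1, the 11-oxo analogue of 35.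
- For it: the ring closure is a favourable 6-exo Michael addition; C13 is fixed by the tether; both lactones are in place. A1 is one reduction from 35, so its endgame is shorter than the four steps that follow 30 here.
- Against it: the spiro quaternary C8 must be built with the right configuration relative to C9 and C10 before the step, and the step does nothing to help. The substrate has several acidic sites besides the methyl group (C9–H, C5–H next to the C6 lactone, the C14 hydrogens γ to the enone). The final reduction must choose the C11 ketone over the C15 ketone and deliver hydride to the C11 face lying under the C15–C16 bridge to give the equatorial alcohol.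
- Comparison: the chosen route offers automatic control of C8, C11 set at the outset from a chiral building block, and a single acidic site in the ring-forming step.

**Alternative 2:** The disconnection is C8–C9 plus C13–C14. Heating would make a 2-bromoacrylate (C8=C14), tethered through O20, add to a C9=C11(OSi)–C12=C13 diene. This forms ring C and the δ-lactone at once and gives A2.
- For it: two C–C bonds and two rings in one step, more than the key step here; the tether links C8 and C9 to C10; the C8 bromide and the C11 enol ether are handles.
- Against it: the diene terminus C9 sits on quaternary C10; ester tethers cyclise reluctantly, so forcing temperatures are likely; the C9 outcome depends on diene geometry and on endo/exo preference. A2 has neither ring D nor C15–C17, C13 is an unfunctionalised CH2, and C11 is at the ketone level. Ring D would need new functionality at C13, a C8–C15 bond from a tertiary bromide and a stereoselective C11 reduction.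
- Comparison: the chosen route forms fewer bonds in its key step but arrives with C13, C11 and the whole ring D carbon set in place.

**Alternative 3:** The disconnection is C8–C14 across a seven-membered ring (C8, C9, C11, C12, C13, C16, C15). The C8 lactone enolate would displace iodide from an iodomethyl group on C13, closing rings C and D together to give A3.
- For it: one step creates quaternary C8 and both carbocycles; A3 is two deprotections from 35, a shorter endgame than here; the C15 ketal shields C16 from epimerisation.
- Against it: it needs a cycloheptane carrying C9, C11, C13 and C16 with ring A attached, harder to build than cyclohexane 29. The C8 enolate has the ketal oxygen on C15 in the β-position and can eliminate it; C5–H of the ring A lactone competes for the base. A tertiary enolate must attack a β-branched primary iodide through a transannular geometry, with O-alkylation as a competitor.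
- Comparison: the chosen route uses an acylation, which is less demanding than this SN2 reaction, and it needs no stereocontrol at C8.

Key step: step 16

Remarks:
- Atoms carry ent-kaurane numbers throughout. Starting materials 1, 2, 13, 15 and 18 are commercial.
- Centres formed as mixtures and erased or irrelevant later are written without a descriptor in the SMILES: C5 in 6–8, the carbinol carbon in 10–12, the acetal or lactol carbon C6, C16 before step 16, and C8 in 26.

## Route

Step 1
Reactants: 1 3-methylcyclohex-2-en-1-one; 2 hex-1-yne
Product: 5 (S)-{[3-((E)-hex-1-en-1-yl)-3-methylcyclohex-1-en-1-yl]oxy}trimethylsilane, via alkenylalane 3 (not isolated), via aluminium enolate 4 (not isolated)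
Conditions: 2, i-Bu2AlH, hexane, 50 °C; then 1, CuTC [Cu(O2CC4H3S)] (10 mol%), chiral N,N-bis(1-arylethyl)-P,P-diphenylphosphinamine ligand (11 mol%, the antipode giving S), Et2O, −30 °C; then Me3SiOTf, −30 → 0 °C
Reagents that add atoms: trimethylsilyl trifluoromethanesulfonate, C[Si](C)(C)OS(=O)(=O)C(F)(F)F
Why: Copper-catalysed asymmetric conjugate addition of an alkenylalane (from syn-hydroalumination of 2) to the β-methyl enone creates quaternary C4 under ligand control. O-Silylation of the regiodefined enolate keeps the C5=C10 enol ether, so that C5 and not C1 reacts next.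

Step 2
Reactants: 5
Product: 6 (3S)-2-(dimethoxymethyl)-3-[(E)-hex-1-en-1-yl]-3-methylcyclohexan-1-one (C2 epimers)
Conditions: HC(OMe)3, BF3·OEt2, CH2Cl2, −78 °C
Reagents that add atoms: trimethyl orthoformate, COC(OC)OC
Why: Mukaiyama-type addition of the silyl enol ether to the dimethoxycarbenium ion puts C6 on C5 at the aldehyde oxidation level. The C5 epimer mixture is harmless because C5 stays enolisable until step 3.

Step 3
Reactants: 6
Product: 9 (3aS,7aR)-3-methoxy-7a-methylhexahydro-2-benzofuran-4(1H)-one (cis-fused; anomers), via keto aldehyde 7 (not isolated), via hydroxy ketone 8 (not isolated)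
Conditions: O3, CH2Cl2–MeOH, −78 °C, then Me2S; NaBH4, EtOH, −78 °C; then CSA (cat.), MeOH, rt
Reagents that add atoms: ozone, [O-][O+]=O
Why: Ozonolysis cuts the alkenyl group down to the C19 aldehyde, and borohydride at −78 °C should reduce this aldehyde much faster than the hindered ketone. Acid-catalysed transacetalisation then closes the five-membered ring on O19, and C5 equilibrates through the enol of the C10 ketone into the cis-fused bicycle.

Step 4
Reactants: 9
Product: 10 4-(benzyloxymethyl)-3-methoxy-7a-methyloctahydro-2-benzofuran-4-ol (ring fusion as in 9; carbinol epimers)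
Conditions: BnOCH2Cl, SmI2, THF, rt
Reagents that add atoms: benzyl chloromethyl ether, ClCOCc1ccccc1
Why: Barbier reaction: SmI2 turns the chloromethyl ether into a benzyloxymethyl-samarium species that adds to the hindered, enolisable ketone without deprotonating it. The new carbinol centre is destroyed in step 13.

Step 5
Reactants: 10
Product: 12 caesium 2-{[4-(benzyloxymethyl)-3-methoxy-7a-methyloctahydro-2-benzofuran-4-yl]oxy}-2-oxoacetate, via methyl oxalate 11 (not isolated)
Conditions: ClC(O)CO2Me, Et3N, DMAP (cat.), CH2Cl2, 0 °C → rt; then CsOH·H2O (1.0 equiv), THF–H2O, rt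
Reagents that add atoms: methyl chlorooxoacetate, COC(=O)C(=O)Cl; caesium hydroxide, [Cs+].[OH-]
Why: The very reactive acid chloride acylates the tertiary alcohol, and the unhindered methyl ester of the mixed oxalate is hydrolysed selectively, giving the half-oxalate salt used as radical precursor.

Step 6
Reactants: 13 ethyl phenyl sulfone
Product: 14 methyl 2-(phenylsulfonyl)propanoate (racemic)
Conditions: LDA [LiN(iPr)2] (2.1 equiv), THF, −78 °C; ClCO2Me; AcOH
Reagents that add atoms: methyl chloroformate, COC(=O)Cl
Why: C-Acylation of the α-sulfonyl carbanion with a chloroformate. The second equivalent of base deprotonates the more acidic product and so prevents double acylation.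

Step 7
Reactants: 14; 15 (1S,4R)-cis-4-acetoxycyclopent-2-en-1-ol
Product: 16 methyl 2-[(1R,4S)-4-hydroxycyclopent-2-en-1-yl]-2-(phenylsulfonyl)propanoate (C16 epimers)
Conditions: NaH, THF, 0 °C; then 15, Pd(PPh3)4 (3 mol%), THF, 40 °C
Reagents that add atoms: none
Why: Tsuji–Trost allylic alkylation: zerovalent palladium ionises the acetate with inversion, and the soft carbanion attacks the allyl terminus remote from the hydroxyl, again with inversion. C13 is therefore set with net retention, the new C13–C16 bond cis to the hydroxyl.

Step 8
Reactants: 16
Product: 17 (1S,4R)-4-[1-(phenylsulfonyl)ethyl]cyclopent-2-en-1-ol (C16 epimers)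
Conditions: LiCl, H2O, DMSO, 140 °C
Reagents that add atoms: none
Why: Krapcho dealkoxycarbonylation: chloride demethylates the ester and the α-sulfonyl carboxylate loses CO2. C16 becomes a CH centre as an epimer mixture, which does not matter.

Step 9
Reactants: 17; 18 3-methoxy-3-oxopropanoic acid (monomethyl malonate)
Product: 19 methyl (1R,4R)-4-[1-(phenylsulfonyl)ethyl]cyclopent-2-en-1-yl propanedioate
Conditions: PPh3, DIAD, THF, 0 °C → rt
Reagents that add atoms: none
Why: Mitsunobu esterification inverts C11 by SN2 displacement of the oxyphosphonium group, giving the trans relation of O11 and the C13 arm that the target needs. The same step installs C7, C8 and C15 as a malonate.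

Step 10
Reactants: 19
Product: 22 methyl (2R,4R)-4-(hydroxymethyl)-1,1-dimethoxy-5-(phenylsulfonyl)hexan-2-yl propanedioate, via aldehyde hydroperoxide 20 (not isolated), via acetal hydroperoxide 21 (not isolated)
Conditions: O3, CH2Cl2–MeOH (5:1), −78 °C; TsOH·H2O (cat.), rt; NaHCO3; NaBH4, 0 °C
Reagents that add atoms: ozone, [O-][O+]=O; methanol, CO
Why: Ozonolysis with unsymmetrical work-up: the primary ozonide should fragment to put the aldehyde at C9, next to the electron-withdrawing acyloxy carbon, and the carbonyl oxide at C14, where methanol traps it. Acid acetalises C9 and borohydride then reduces the C14 methoxy hydroperoxide to the primary alcohol, so the two termini leave the step differentiated.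

Step 11
Reactants: 22
Product: 23 methyl (2R,4S)-4-(chloromethyl)-1,1-dimethoxy-5-(phenylsulfonyl)hexan-2-yl propanedioate
Conditions: PPh3, CCl4, CH2Cl2, 40 °C
Reagents that add atoms: carbon tetrachloride, ClC(Cl)(Cl)Cl
Why: Appel chlorination of the primary alcohol under neutral conditions. The β-branched chloride is inert in steps 12 and 13 and is activated only in step 14.

Step 12
Reactants: 23
Product: 25 methyl (5R)-5-[(2S)-2-(chloromethyl)-3-(phenylsulfonyl)butyl]-2-oxo-2,5-dihydrofuran-3-carboxylate, via aldehyde 24 (not isolated)
Conditions: TFA–H2O (4:1), CH2Cl2, 0 °C → rt; then piperidine (0.1 equiv), AcOH (0.3 equiv), 4 Å MS, CH2Cl2, 0 °C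
Reagents that add atoms: none
Why: Acid hydrolysis frees the C9 aldehyde, and the tethered malonate condenses with it in an intramolecular Knoevenagel reaction that can only give the five-membered ring. The buffered amine keeps γ-deprotonation at C11 slow, so C11 and C13 stay intact.

Step 13
Reactants: 12; 25
Product: 26 lactone ester (3-methoxycarbonyl-γ-butyrolactone; C9 carries the ring A acetal with C20–OBn trans to the C11 side chain; C14–Cl; C8 epimers)
Conditions: Ir[dF(CF3)ppy]2(dtbbpy)PF6 (1 mol%), H2O (10 equiv), DME–DMF (3:1), blue LEDs, 25–40 °C
Reagents that add atoms: none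
Why: Photoredox Giese coupling: the excited iridium complex oxidises the oxalate, which loses two CO2 and gives the tertiary C10 radical. This adds to C9 of the butenolide anti to the C11 substituent, and the acceptor meets C10 on the face away from the fused acetal ring and the axial C19 (equatorial attack), which sets C9 and C10. The α-carbonyl radical is then reduced and protonated.

Step 14
Reactants: 26
Product: 27 bridged lactone (7-oxo-6-oxabicyclo[3.2.1]octane; ring C closed; O11–C7 lactone; C15 methyl ester on C8)
Conditions: Cs2CO3, NaI (0.2 equiv), DMF, 50 °C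
Reagents that add atoms: none
Why: Intramolecular 6-exo-tet alkylation of the lactone ester enolate at C14, with iodide catalysis, closes ring C; carbonate does not touch the sulfone α-hydrogen. The tether forces C14 onto the C12 face of the lactone, anti to ring A, so the C7 lactone carbonyl and the C15 ester on C8 are placed unambiguously.

Step 15
Reactants: 27
Product: 29 key precursor (ring C 1,1-dimethyl diester; C11–OTBS; C13 1-(phenylsulfonyl)ethyl arm; C20–OBn; ring A methyl acetal), via hydroxy diester 28 (not isolated)
Conditions: NaOMe (0.3 equiv), MeOH, 0 °C; AcOH, concentrate cold; then t-BuMe2SiOTf, 2,6-lutidine, CH2Cl2, −78 → 0 °C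
Reagents that add atoms: methanol, CO; tert-butyldimethylsilyl trifluoromethanesulfonate, CC(C)(C)[Si](C)(C)OS(=O)(=O)C(F)(F)F
Why: Methoxide-catalysed transesterification opens the strained bridged lactone to the gem-dimethyl diester, which makes C8 prochiral. Immediate silylation of O11 blocks re-lactonisation and lets ring C flip into the chair needed in step 16.

Step 16
Reactants: 29
Product: 30 β-keto sulfone (bicyclo[3.2.1]octane with C15 ketone; 16-methyl-16-phenylsulfonyl; C7 methyl ester)
Conditions: LDA [LiN(iPr)2] (1.3 equiv), THF, −78 → −20 °C; AcOH, −78 °C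
Reagents that add atoms: none
Why: LDA removes the C16 hydrogen next to the sulfone, the only acidic C–H in 29, since neither ester on C8 has an α-hydrogen and ring A is held at the acetal level; a silylamide base would be about five pKa units too weak, and the product has no acidic hydrogen that could pull such an equilibrium forward. In the ring C chair with the C13 arm and one C8 ester 1,3-diaxial (C10 axial on C9, O11 equatorial), the carbanion adds to that ester carbonyl and methoxide leaves, an intramolecular Claisen-type acylation of an α-sulfonyl carbanion, which is a known route to cyclic β-keto sulfones. Ring D closes in 5-exo-trig mode at the ester carbonyl and the bicyclo[3.2.1]octane results. C8 becomes stereogenic by diastereotopic group selection: only the ester sharing a face with the C13 arm can bridge, the other would need a trans-bridged bicycle, so C8 follows from C13 as set in step 7. At C16 the phenylsulfonyl group should take the exo position and the methyl the endo one on steric grounds, but this centre is reset in step 20 and both C16 epimers of 29 pass through the same carbanion. The step needs site-selective deprotonation and ester selection, secured by the absence of other acidic C–H bonds and by the ring geometry. It also needs the diaxial chair, which costs energy but is reachable under Curtin–Hammett conditions now that O11 is no longer tied to C7. The mixture is quenched cold with acetic acid so that lithium methoxide cannot reopen the non-enolisable β-keto sulfone by retro-Claisen attack.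

Step 17
Reactants: 30
Product: 31 lactol (C6 hemiacetal; C11–OTBS; C20–OBn; C7 methyl ester; C16 sulfone)
Conditions: AcOH–THF–H2O (3:1:1), 40 °C
Reagents that add atoms: water, O
Why: Mild aqueous acid hydrolyses the methyl acetal to the lactol. The hindered secondary silyl ether, the benzyl ether and the non-enolisable β-keto ester and β-keto sulfone are expected to survive.

Step 18
Reactants: 31
Product: 32 γ-lactone (C6 lactone; C11–OTBS; C20–OBn; C7 methyl ester; C16 sulfone)
Conditions: TEMPO (0.2 equiv), PhI(OAc)2, CH2Cl2, rt
Reagents that add atoms: none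
Why: Oxoammonium (TEMPO) oxidation of the lactol gives the C6 γ-lactone; no other oxidisable hydroxyl is present.

Step 19
Reactants: 32
Product: 34 16-(phenylsulfonyl)guidongnin C (bis-lactone sulfone; free C11–OH), via primary alcohol 33 (not isolated)
Conditions: H2 (1 atm), Pd(OH)2/C, EtOAc–MeOH, rt; then 1 M HCl, THF, 40 °C
Reagents that add atoms: none
Why: Hydrogenolysis removes the C20 benzyl ether; aqueous acid then cleaves the silyl ether and lactonises O20 onto the C7 ester. O11 cannot compete, because the bicycle holds C7 anti to C11 across C8–C9.

Step 20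
Reactants: 34
Product: 35 guidongnin C
Conditions: SmI2 (2.5 equiv), THF–MeOH, −78 °C; pH 7 buffer
Reagents that add atoms: none
Why: Reductive desulfonylation of the α-sulfonyl ketone by two single-electron transfers gives a samarium enolate. Kinetic protonation on the less hindered exo face (the side of C14) puts hydrogen exo and the methyl endo, as in the target. Doing this last keeps the epimerisable C16 centre away from acid and base.

## Compound list

1 | 3-methylcyclohex-2-en-1-one | CC1=CC(=O)CCC1 | starting material
2 | hex-1-yne | CCCCC#C | starting material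
3 | (E)-hex-1-en-1-yl-diisobutylaluminium | CCCC/C=C/[Al](CC(C)C)CC(C)C | intermediate
4 | diisobutylaluminium enolate of (S)-3-[(E)-hex-1-enyl]-3-methylcyclohexanone | CCCC/C=C/[C@]1(C)CCCC(O[Al](CC(C)C)CC(C)C)=C1 | intermediate
5 | (S)-{[3-((E)-hex-1-en-1-yl)-3-methylcyclohex-1-en-1-yl]oxy}trimethylsilane | CCCC/C=C/[C@]1(C)CCCC(O[Si](C)(C)C)=C1 | intermediate
6 | (3S)-2-(dimethoxymethyl)-3-[(E)-hex-1-en-1-yl]-3-methylcyclohexan-1-one (C2 epimers) | CCCC/C=C/[C@]1(C)CCCC(=O)C1C(OC)OC | intermediate
7 | (1R)-2-(dimethoxymethyl)-1-methyl-3-oxocyclohexane-1-carbaldehyde | O=C[C@]1(C)CCCC(=O)C1C(OC)OC | intermediate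
8 | (3R)-2-(dimethoxymethyl)-3-(hydroxymethyl)-3-methylcyclohexan-1-one | OC[C@]1(C)CCCC(=O)C1C(OC)OC | intermediate
9 | (3aS,7aR)-3-methoxy-7a-methylhexahydro-2-benzofuran-4(1H)-one (anomers) | O=C1CCC[C@@]2(C)COC(OC)[C@@H]12 | intermediate
10 | 4-(benzyloxymethyl)-3-methoxy-7a-methyloctahydro-2-benzofuran-4-ol (ring fusion as in 9) | OC1(COCc2ccccc2)CCC[C@@]2(C)COC(OC)[C@@H]12 | intermediate
11 | methyl oxalate of 10 | COC(=O)C(=O)OC1(COCc2ccccc2)CCC[C@@]2(C)COC(OC)[C@@H]12 | intermediate
12 | caesium half-oxalate of 10 | [Cs+].[O-]C(=O)C(=O)OC1(COCc2ccccc2)CCC[C@@]2(C)COC(OC)[C@@H]12 | intermediate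
13 | ethyl phenyl sulfone | CCS(=O)(=O)c1ccccc1 | starting material
14 | methyl 2-(phenylsulfonyl)propanoate | COC(=O)C(C)S(=O)(=O)c1ccccc1 | intermediate
15 | (1S,4R)-cis-4-acetoxycyclopent-2-en-1-ol | C1=C[C@@H](O)C[C@H]1OC(C)=O | starting material
16 | methyl 2-[(1R,4S)-4-hydroxycyclopent-2-en-1-yl]-2-(phenylsulfonyl)propanoate | C1=C[C@@H](O)C[C@H]1C(C)(C(=O)OC)S(=O)(=O)c1ccccc1 | intermediate
17 | (1S,4R)-4-[1-(phenylsulfonyl)ethyl]cyclopent-2-en-1-ol | C1=C[C@@H](O)C[C@H]1C(C)S(=O)(=O)c1ccccc1 | intermediate
18 | 3-methoxy-3-oxopropanoic acid | COC(=O)CC(=O)O | starting material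
19 | methyl (1R,4R)-4-[1-(phenylsulfonyl)ethyl]cyclopent-2-en-1-yl propanedioate | C1=C[C@H](OC(=O)CC(=O)OC)C[C@H]1C(C)S(=O)(=O)c1ccccc1 | intermediate
20 | aldehyde hydroperoxide (C9 aldehyde, C14 methoxy hydroperoxide) | O=C[C@H](OC(=O)CC(=O)OC)C[C@H](C(OC)OO)C(C)S(=O)(=O)c1ccccc1 | intermediate
21 | acetal hydroperoxide (C9 dimethyl acetal, C14 methoxy hydroperoxide) | COC(OC)[C@H](OC(=O)CC(=O)OC)C[C@H](C(OC)OO)C(C)S(=O)(=O)c1ccccc1 | intermediate
22 | methyl (2R,4R)-4-(hydroxymethyl)-1,1-dimethoxy-5-(phenylsulfonyl)hexan-2-yl propanedioate | COC(OC)[C@H](OC(=O)CC(=O)OC)C[C@H](CO)C(C)S(=O)(=O)c1ccccc1 | intermediate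
23 | methyl (2R,4S)-4-(chloromethyl)-1,1-dimethoxy-5-(phenylsulfonyl)hexan-2-yl propanedioate | COC(OC)[C@H](OC(=O)CC(=O)OC)C[C@H](CCl)C(C)S(=O)(=O)c1ccccc1 | intermediate
24 | methyl (2R,4S)-4-(chloromethyl)-1-oxo-5-(phenylsulfonyl)hexan-2-yl propanedioate | O=C[C@H](OC(=O)CC(=O)OC)C[C@H](CCl)C(C)S(=O)(=O)c1ccccc1 | intermediate
25 | methyl (5R)-5-[(2S)-2-(chloromethyl)-3-(phenylsulfonyl)butyl]-2-oxo-2,5-dihydrofuran-3-carboxylate | COC(=O)C1=C[C@@H](C[C@H](CCl)C(C)S(=O)(=O)c2ccccc2)OC1=O | intermediate
26 | lactone ester with the C9–C10 bond (C8 epimers) | CC(S(=O)(=O)c1ccccc1)[C@@H](CCl)C[C@H]1OC(=O)C(C(=O)OC)[C@@H]1[C@@]1(CCC[C@@]2(C)COC(OC)[C@H]21)COCc1ccccc1 | intermediate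
27 | bridged lactone with ring C closed | CC(S(=O)(=O)c1ccccc1)[C@@H]1C[C@H]2OC(=O)[C@](C1)(C(=O)OC)[C@@H]2[C@@]1(CCC[C@@]2(C)COC(OC)[C@H]21)COCc1ccccc1 | intermediate
28 | hydroxy diester (free C11–OH) | CC(S(=O)(=O)c1ccccc1)[C@@H]1C[C@@H](O)[C@@H]([C@@]2(CCC[C@@]3(C)COC(OC)[C@H]32)COCc2ccccc2)C(C(=O)OC)(C(=O)OC)C1 | intermediate
29 | key precursor (gem-diester, C11–OTBS, C20–OBn) | CC(S(=O)(=O)c1ccccc1)[C@@H]1C[C@@H](O[Si](C)(C)C(C)(C)C)[C@@H]([C@@]2(CCC[C@@]3(C)COC(OC)[C@H]32)COCc2ccccc2)C(C(=O)OC)(C(=O)OC)C1 | intermediate
30 | β-keto sulfone (ring D closed) | C[C@@]1(S(=O)(=O)c2ccccc2)C(=O)[C@]2(C(=O)OC)C[C@H]1C[C@@H](O[Si](C)(C)C(C)(C)C)[C@H]2[C@@]1(CCC[C@@]2(C)COC(OC)[C@H]21)COCc1ccccc1 | intermediate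
31 | lactol | C[C@@]1(S(=O)(=O)c2ccccc2)C(=O)[C@]2(C(=O)OC)C[C@H]1C[C@@H](O[Si](C)(C)C(C)(C)C)[C@H]2[C@@]1(CCC[C@@]2(C)COC(O)[C@H]21)COCc1ccccc1 | intermediate
32 | γ-lactone | C[C@@]1(S(=O)(=O)c2ccccc2)C(=O)[C@]2(C(=O)OC)C[C@H]1C[C@@H](O[Si](C)(C)C(C)(C)C)[C@H]2[C@@]1(CCC[C@@]2(C)COC(=O)[C@H]21)COCc1ccccc1 | intermediate
33 | primary alcohol (free C20–OH) | C[C@@]1(S(=O)(=O)c2ccccc2)C(=O)[C@]2(C(=O)OC)C[C@H]1C[C@@H](O[Si](C)(C)C(C)(C)C)[C@H]2[C@@]1(CCC[C@@]2(C)COC(=O)[C@H]21)CO | intermediate
34 | 16-(phenylsulfonyl)guidongnin C | C[C@@]1(S(=O)(=O)c2ccccc2)C(=O)[C@]23C[C@H]1C[C@@H](O)[C@H]2[C@@]1(CCC[C@@]2(C)COC(=O)[C@H]21)COC3=O | intermediate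
35 | guidongnin C | C[C@H]1C(=O)[C@]23C[C@H]1C[C@@H](O)[C@H]2[C@@]1(CCC[C@@]2(C)COC(=O)[C@H]21)COC3=O | target

## Step count and uncertain steps

Total: 20 steps. Longest linear sequence: 15 steps (13 → 35, steps 6–12 and 13–20). The ring A branch (steps 1–5) joins at step 13.

**Step 16 (key step).** The acylation may stall or run backwards. The reactive chair has C10 and the C13 arm axial, the tetrahedral intermediate can collapse to starting material, and lithium methoxide can attack the strained non-enolisable ketone. The fallback singles out the C15 carbonyl chemically and makes it a better acyl donor. It sets out from 27. Me3SnOH in hot 1,2-dichloroethane cleaves only the methyl ester on C8 and gives lactone acid F1; if the lactone opens it can only re-close on O11, because C7 alone is cis to O11. NaOMe in MeOH followed by t-BuMe2SiOTf and 2,6-lutidine, with a mild K2CO3–MeOH work-up to free the acid, gives acid ester F2 (C7 methyl ester, C15 acid, O11 silyl ether). Carbonyldiimidazole gives acyl imidazolide F3. LDA at −78 °C then forms the C16 carbanion, which is acylated by the imidazolide; the leaving group does not add back. The route is rejoined at 30.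

**Step 13.** The hindered tertiary radical may be reduced or disproportionate instead of adding. The butenolide may lose its C11 configuration by γ-deprotonation under the basic oxalate. Face selection at C10 may be incomplete. The fallback makes the same radical by hydrogen-atom transfer to an alkene, without a basic salt. It sets out from 9. KN(SiMe3)2 and PhNTf2 give enol triflate F4 (C10=C1). Stille coupling with Bu3SnCH2OBn (Pd(PPh3)4, LiCl, CuI) gives alkene F5. Fe(acac)3 and PhSiH3 in EtOH at 60 °C with 25 transfer hydrogen to C1, and the C10 radical adds to the butenolide as before. The route is rejoined at 26.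

**Step 10.** The primary ozonide may fragment without regiocontrol, since the C13 arm is also electron-withdrawing, which would give the wrong acetal/alcohol pair. Acidic methanol may also begin to cleave the malonate ester. The fallback lets ring size tell the termini apart and closes ring C by an aldol reaction. It sets out from 19. Ozonolysis in CH2Cl2 with PPh3 work-up gives dialdehyde F6. Piperidinium acetate condenses the malonate with C9 only (five-membered ring) and gives butenolide aldehyde F7; the buffer must stay weakly acidic so that sulfinate is not eliminated next to the C14 aldehyde. Coupling with 12 under the conditions of step 13, followed if needed by Cs2CO3, lets the C8 enolate add to the C14 aldehyde and gives hydroxy lactone F8. Thiocarbonyldiimidazole gives thiocarbamate F9, and Bu3SnH with AIBN (Barton–McCombie) removes the C14 oxygen. The route is rejoined at 27.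

**Step 20.** Protonation may occur partly on the endo face, or C16 may equilibrate during work-up, because the target epimer (methyl endo) is probably not the more stable one. The fallback makes C16 by hydrogenation in place of protonation. It sets out from 34, whose reduction product is taken on as the mixture of 35 and its C16 epimer F10. Me3SiOTf and Et3N give bis-silyl enol ether F11. Pd(OAc)2 in MeCN (Saegusa–Ito oxidation, where only the methyl hydrogens can be eliminated because a bridgehead alkene is excluded), followed by citric acid work-up, gives 16-methylene ketone F12. Hydrogenation over Pd/C in EtOAc adds hydrogen on the exo face. The route is rejoined at 35.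

## Further compounds

F1 | step 16 | lactone acid (27 with C15 carboxylic acid) | CC(S(=O)(=O)c1ccccc1)[C@@H]1C[C@H]2OC(=O)[C@](C1)(C(=O)O)[C@@H]2[C@@]1(CCC[C@@]2(C)COC(OC)[C@H]21)COCc1ccccc1
F2 | step 16 | acid ester (C7 methyl ester, C15 acid, C11–OTBS) | CC(S(=O)(=O)c1ccccc1)[C@@H]1C[C@@H](O[Si](C)(C)C(C)(C)C)[C@@H]([C@@]2(CCC[C@@]3(C)COC(OC)[C@H]32)COCc2ccccc2)[C@](C(=O)OC)(C(=O)O)C1
F3 | step 16 | acyl imidazolide (C15) | CC(S(=O)(=O)c1ccccc1)[C@@H]1C[C@@H](O[Si](C)(C)C(C)(C)C)[C@@H]([C@@]2(CCC[C@@]3(C)COC(OC)[C@H]32)COCc2ccccc2)[C@](C(=O)OC)(C(=O)n2ccnc2)C1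
F4 | step 13 | enol triflate of 9 (C10=C1) | O=S(=O)(OC1=CCC[C@@]2(C)COC(OC)[C@@H]12)C(F)(F)F
F5 | step 13 | alkene (C10=C1 with CH2OBn on C10) | c1ccccc1COCC1=CCC[C@@]2(C)COC(OC)[C@@H]12
F6 | step 10 | dialdehyde (C9 and C14 aldehydes) | O=C[C@H](OC(=O)CC(=O)OC)C[C@H](C=O)C(C)S(=O)(=O)c1ccccc1
F7 | step 10 | butenolide aldehyde | COC(=O)C1=C[C@@H](C[C@H](C=O)C(C)S(=O)(=O)c2ccccc2)OC1=O
F8 | step 10 | hydroxy lactone (27 with C14–OH) | CC(S(=O)(=O)c1ccccc1)[C@@H]1C[C@H]2OC(=O)[C@](C1O)(C(=O)OC)[C@@H]2[C@@]1(CCC[C@@]2(C)COC(OC)[C@H]21)COCc1ccccc1
F9 | step 10 | thiocarbamate (C14 O-imidazole-1-carbothioate) | CC(S(=O)(=O)c1ccccc1)[C@@H]1C[C@H]2OC(=O)[C@](C1OC(=S)n3ccnc3)(C(=O)OC)[C@@H]2[C@@]1(CCC[C@@]2(C)COC(OC)[C@H]21)COCc1ccccc1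
F10 | step 20 | 16-epi-guidongnin C | C[C@@H]1C(=O)[C@]23C[C@H]1C[C@@H](O)[C@H]2[C@@]1(CCC[C@@]2(C)COC(=O)[C@H]21)COC3=O
F11 | step 20 | bis-silyl enol ether (C15 enol ether, O11–SiMe3) | CC1=C(O[Si](C)(C)C)[C@]23C[C@H]1C[C@@H](O[Si](C)(C)C)[C@H]2[C@@]1(CCC[C@@]2(C)COC(=O)[C@H]21)COC3=O
F12 | step 20 | 16-methylene ketone | C=C1C(=O)[C@]23C[C@H]1C[C@@H](O)[C@H]2[C@@]1(CCC[C@@]2(C)COC(=O)[C@H]21)COC3=O
A1 | alternative 1 | 11-oxo bis-lactone | C[C@H]1C(=O)[C@]23C[C@H]1CC(=O)[C@H]2[C@@]1(CCC[C@@]2(C)COC(=O)[C@H]21)COC3=O
A2 | alternative 2 | lactone-fused ring C silyl enol ether with C8 bromide | Br[C@]12CCC=C(O[Si](C)(C)C(C)(C)C)[C@H]1[C@@]3(CCC[C@@]4(C)COC(=O)[C@H]43)COC2=O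
A3 | alternative 3 | protected target (C15 dioxolane, C11 silyl ether) | C[C@H]1C2(OCCO2)[C@]34C[C@H]1C[C@@H](O[Si](C)(C)C(C)(C)C)[C@H]3[C@@]1(CCC[C@@]2(C)COC(=O)[C@H]21)COC4=O
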